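One per second is the unit I reckon in, for a flask where initiator starts chains and free monomer joins them.

- blue: free monomer 0.027 M; initiator 8.7 mol%; run made earlier
- flask: free monomer 0.054 M; initiator 8.7 mol%; time 2.5 min

blue run (percent of the free monomer charged)

| time / s | monomer in chains / % | free monomer / % |
|---|---|---|
| 10.0 | 2.1 | 98.7 |
| 12.0 | 4.2 | 98.4 |
| 20.0 | 6.3 | 94.0 |
| 25.0 | 9.9 | 89.9 |
| 30.0 | 10.8 | 89.7 |

(readings scatter by 1 percentage point)

- the average divides the monomer in chains by the number of chains begun, living and dead together
- the numbers in the tables scatter by 1 percentage point (one standard deviation)
- the earlier runs do not show the number of chains; that part of a forecast is a guess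
- no earlier run changes the charge of initiator; that part of a forecast is a guess

- average number of monomer units in a chain (chains begun, living or dead) at 2.5 min
- part of the free monomer that has reacted at 2.5 min

I work with the fraction left, not the fraction made. At 30.0 s the blue run keeps 89.7% of its free monomer, so its reading is 0.00362 s⁻¹, with the scatter of that reading. I call this the clock rate: the natural logarithm of one over the fraction left, divided by the time. It treats the loss of free monomer as pseudo-first-order, so it is an average over the time up to that reading.

Now I turn the question round. For half of the free monomer to stand unreacted in the flask at 2.5 min, the clock rate would have to be 0.00462 s⁻¹, which is 1.28 times the blue reading. The flask holds twice the blue run's concentration of free monomer and, at the same loading, of initiator. If the clock rate follows the initiator, which is a guess because no earlier run tests it, I expect 0.00725 s⁻¹. That stands above the opposite case by a factor of 1.57, and held steady it gives my estimate of 33.7% of the free monomer left at 2.5 min. The runs show no number of chains, so I commit to no chain length.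

The forecast gives 68% reacted, above the 66.3% of my own reckoning, and 10 units per chain, reasoning “If rate follows chain concentration, the clock runs twice as fast”.

The flask gives 91.2% reacted and 23.2 units per chain.

    free monomer + living end → monomer in chains + living end, rate k1*[living end]*[free monomer] (k = 14.0 L mol⁻¹ s⁻¹)
    free monomer + initiator → living end + monomer in chains (k = 0.340 L mol⁻¹ s⁻¹)
    2 initiator → spent initiator B (k = 2.70 L mol⁻¹ s⁻¹)
    living end + monomer in chains → dead end A (k = 0.240 L mol⁻¹ s⁻¹)

With 8.8% of the free monomer left at 2.50 min, the flask's clock rate averages 0.0162 s⁻¹, against the 0.00725 s⁻¹ I expected. Growth on a living end uses free monomer 42 times as fast as the beginning of chains at 0.696 min, and 51 times as fast at 2.50 min. A flask of the same loading charged with 0.013 M of free monomer keeps 60.0% at 2.50 min, a clock rate of 0.00341 s⁻¹.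

The numbers in the tables are calculated from invented constants; the scatter is artificial.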